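**Your hunch.** I cannot integrate this scheme at the blackboard, so I cannot give you a row by hand. I can test your hunch that more substrate simply buys more target.

    substrate + intermediate D → side product (k1 = 6.1 /M/s)
    intermediate A → intermediate D (k2 = 0.020 /s)
    substrate ⇌ intermediate C (K3 = 1.4, k3 = 0.088 /s)
    substrate + partner ⇌ intermediate B (K4 = 96 /M, k4 = 1.1 /M/s)
    intermediate D ⇌ target (K5 = 0.35, k5 = 0.10 /s)
    substrate + partner → intermediate A (k6 = 8.2 /M/s)
    intermediate B ⇌ intermediate E (K7 = 0.82, k7 = 0.019 /s)

| flask | substrate | partner | time |
|---|---|---|---|
| south-east | 0.0060 M | 0.0120 M | 1.5 min |
| north-west | 0.010 M | 0.0120 M | 1.5 min |
| east | 0.015 M | 0.0120 M | 1.5 min |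
| south-west | 0.025 M | 0.0120 M | 1.5 min |

- percentages count the substrate that a species holds: one side product counts as two
- "hardly changes" means that all values lie within two and a half points (for a concentration: within two and a half percent of the largest)
- run time (south-east): 1.5 min

* [target] at the end for south-east, north-west, east, south-west, in this order
* how that number moves from the first to the last of them (falls all the way / rises, then falls / hardly changes / rises all the way / falls, then rises)

**One pool.** Intermediate D and target relax into each other with a half-life by step 5 alone of 1.80 s, far shorter than the run of 1.5 min, so I treat them as one pool, of which intermediate D holds a fraction 0.741.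

**Time removed.** Of the takers of substrate I compare two: intermediate D turns it into side product, and partner turns it into intermediate A. I divide the first rate by the second, so [substrate] cancels and time drops out. What remains is the robbery factor, a selectivity factor: the substrate lost to the pool per substrate taken by partner into intermediate A, when pool and [partner] stand equal, 0.551. The ratio of the two rates is this factor times the pool over [partner].

**Break-even.** The pool cannot hold more than partner has delivered, so the ratio reaches one after at least 0.00774 M of partner is used. South-east charges less substrate than that: even with its whole charge in the pool, the ratio is 0.551. South-west charges more substrate than partner, which makes partner the limiting reagent there, with 0.0130 M of substrate unmatched. Intermediate A stands between partner and the pool, and its half-life by step 2 alone, 0.58 min, is shorter than the run by a factor of 2.59, so I expect the turn above 0.00774 M. So I commit to a rise out of south-east and a fall into south-west, but my reckoning gives a direction and no row.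

**The forecast.** The forecast goes further, with 8.200 × 10⁻⁴ M, 0.00112 M, 0.00125 M and 9.000 × 10⁻⁴ M, so that [target] rises, then falls. Its grounds include that "the pool is still building" at the end of the run.

**The outcome.** The simulation gives 8.32 × 10⁻⁴ M, 0.00117 M, 0.00129 M and 9.47 × 10⁻⁴ M, so [target] rises, then falls, turning at 0.015 M with 0.00129 M. At the end of south-west, 2.3% of the partner charge stands beside 13% of the substrate charge. The robbery factor, applied to the pool and [partner] at the end, gives a ratio of 0.267 in south-east, 1.56 in east and 7.23 in south-west.

(The rate constants were chosen freely; the flask was simulated.)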